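# Proposed synthesis of CNP0253987.1 by asymmetric hydroacylation and Baeyer–Villiger oxygen insertion

## The problem

The target 20 is a 1,1,3-triarylpropane. Its single stereogenic methine C* carries ring A (4-hydroxyphenyl), ring B and a CH2–CH2 chain that ends at ring C (4-hydroxy-2-methoxyphenyl). Ring B is numbered from the carbon bonded to C* as C1. It is a resorcinol with hydroxyl groups at C4 and C6 and a 3-(4-hydroxyphenyl)-3-oxopropyl arm at C3.

C* has the R configuration and is the only stereocentre, so nothing in the molecule can relay chirality to it. It is a diarylmethine whose two aryl groups differ only in substitution pattern. It therefore has to be set by a catalyst, in a setting where the two rings are clearly different.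

The two carbon substituents of ring B each sit ortho to an oxygen on a 1,2,4,5-tetrasubstituted ring. This pattern is safer to fix from a defined precursor than by late substitution on a polyphenol.

Four phenols must be freed at the end while the ring C methyl ether stays, which points to benzyl ethers and a neutral final hydrogenolysis. The arm ketone is reducible. As a 4-oxygenated aryl ketone it is also oxidised by peracids, and under acid it can close onto the C4 phenol. The free resorcinol is sensitive to air and acid.

The feature that opens the molecule is that C1 of ring B bears C* and its neighbour C6 bears oxygen. If that oxygen is left out and C6 is bonded instead to the carbon that becomes the CH2 next to ring C, drawn as a ketone, the unit C6–C(=O)–CH2–C*–C1 is a 3-arylindan-1-one. Such a ketone is what the enantioselective intramolecular hydroacylation of a 2-(1-arylvinyl)benzaldehyde delivers, and a Baeyer–Villiger oxidation then returns the oxygen to C6.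

The price is that the former carbonyl carbon leaves this sequence at the acid oxidation level. It must be brought down to CH2 and joined to ring C without touching the arm ketone.

## Retrosynthesis

**20 ⇒ 19.** The four phenolic O–H bonds are traced back to O–benzyl bonds. Benzyl is preferred over methyl, which could not be told apart from the ring C methoxy group, and over silyl, which would be at risk in the basic and organometallic steps. Compound 19 already has the full carbon skeleton, C* and the arm ketone. The forward step must remove four benzyl groups under neutral conditions and leave a deactivated aryl ketone alone.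

**19 ⇒ 15 + 17 (through 18).** The bond between the chain CH2 and the ipso carbon of ring C is cut. The neighbouring option is to add a ring C aryl metal to the lactone carbonyl of 9. That would create a benzylic oxygen which then has to be removed reductively beside the arm ketone, and it risks double addition. Cutting at the sp3–sp2 bond needs only a primary iodide 15 and the aryl bromide 17. The forward Negishi coupling passes through the alkylzinc iodide 18, which tolerates the ketone. Compound 17 is one benzylation from the phenol 16.

**15 ⇒ 14 ⇒ 11 + 13.** The iodide comes from the primary alcohol 14. In 14 the bond between C3 of ring B and the first CH2 of the arm is cut. The forward reaction is a Heck reaction of the aryl bromide 11 with the allylic alcohol 13. It delivers the arm at the ketone oxidation level, so the arm needs no protecting group. The arm is deliberately added after the oxygen insertion. A 4-alkoxyphenyl ketone is a better Baeyer–Villiger substrate than the indanone. Its ketal would not be safe under acid-promoted peracid conditions. The ketone would also be reduced together with the lactone. A bromine atom therefore holds the place of the arm from the first step. Compound 13 is one Grignard addition from the aldehyde 12.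

**11 ⇒ 10 ⇒ 9.** The primary alcohol and the C6 benzyl ether of 11 are traced back to the lactone 9 through the diol 10. Reduction opens the lactone to a phenol and a primary alcohol. Selective benzylation of the phenol gives all ring oxygens the same protecting group and stops the phenol from closing onto the chain later. Both operations are simple. They turn the acid-level carbon into the CH2–OH needed for the coupling.

**9 ⇒ 8.** The C6–O bond is cut, which is a Baeyer–Villiger transform back to the 3-arylindan-1-one 8. The forward reaction needs aryl migration in preference to CH2 migration. With no ketal and no second ketone in 8, the acid-promoted conditions established for 3-arylindanones can be used. The bromine para to the migrating carbon is only a weak deactivator.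

**8 ⇒ 7.** The acyl–CH2 bond and the C*–H bond are cut, which opens the five-membered ring to the 2-(1-arylvinyl)benzaldehyde 7. This is the step that carries the plan. It makes a ring, a C–C bond and C* at once from an achiral aldehyde. It works in a chelate where ring B is tied to the metal and ring A is not, so the two aryl groups at C* are no longer alike. The forward reaction asks for catalyst-controlled face selection and for tolerance of the aryl bromide.

**7 ⇒ 3 + 6, and the building blocks.** The biaryl-type bond between ring B and the vinyl carbon is cut. The forward reaction is a Suzuki–Miyaura coupling of the iodide 3 with the alkenyl boronate 6. The iodine must react and the bromine must stay. Compound 3 comes from commercial 4-bromo-3-hydroxybenzaldehyde 1 by para iodination to 2 and benzylation. Compound 6 comes from 4'-(benzyloxy)acetophenone 4 through the enol triflate 5. All oxygen and halogen positions of ring B are thus fixed by the choice of 1.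

## Roads not taken

**Alternative 1: desymmetrising C–H lactonisation.** The cut is the C6–O bond of ring B, made directly on the symmetric acid 3,3-bis[4-(benzyloxy)phenyl]propanoic acid A1. In the forward step divalent palladium with a chiral mono-N-protected amino acid ligand and PhI(OAc)2 would oxidise one ortho C–H of one of the two enantiotopic rings through a tetravalent palladium intermediate. This would close the lactone A2 with C* set.

- Merits: it is the shortest way to a 4-aryldihydrocoumarin. It needs no indanone and no oxygen insertion, and A1 is available in very few steps. In step count up to the lactone it is better than the chosen plan.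
- Weak points: because the two rings of A1 must be identical, A2 carries nothing at the ring B carbon that needs the arm. A later electrophilic substitution on A2 would have to choose between the position para to the lactone oxygen, the position between the two oxygens, and ring A. The enantio-determining C–H cleavage has the prochiral carbon β to the carboxylate and runs through a larger palladacycle than the well-precedented benzofuranone case. The oxidant also meets electron-rich benzyloxyarenes.
- Comparison: the chosen plan is longer to its lactone 9. In return the arm position is fixed as bromine from the first compound, and C* is set by a reaction class already shown on 2-(1-substituted vinyl)benzaldehydes.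

**Alternative 2: ring A built by cobalt-catalysed cycloaddition.** The cut removes two C–C bonds of ring A. The alkyne A3, which already holds C*, ring B, the ketal-protected arm and the ring C chain, would react with a 2-silyloxybutadiene under CoBr2(dppe), zinc and ZnI2. This would give the 1,4-cyclohexadiene A4, which still has to be dehydrogenated and desilylated to the phenol.

- Merits: the oxygen of ring A ends up para to C* without ambiguity. The conditions are neutral. The problem of telling two aryl rings apart at C* is avoided because ring A arrives as an alkyne, for which enantioselective methods exist.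
- Weak points: the key step sets no stereocentre and forms no bond of the chain, so the hardest problem is only moved into the preparation of A3. In A3, C* is a propargylic and benzylic C–H that can isomerise towards an allene under base or metal catalysis. Ring A is the one part of the molecule that can be bought intact, and here it costs a cycloaddition, an aromatisation and a deprotection.
- Comparison: this road is better only in how cleanly it separates ring A from ring B at C*. The chosen plan answers that with the chelate of its key step and creates C* and a ring in the same operation.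

**Alternative 3: three-component conjunctive coupling.** The cuts are the C*–ring A bond and the bond from Cβ to the benzylic carbon of ring C. A boron ate complex from a ring B styrenyl metal and a ring C benzylic boronic ester would react with a ring A aryl triflate under Pd(OAc)2 and a chiral MandyPhos ligand. The 1,2-metallate shift would give the boronic ester A5.

- Merits: it is the most convergent of the four roads. Three separately made aryl units meet in one step that also sets C*. On paper it is shorter than the chosen plan.
- Weak points: A5 carries a boronic ester and a second stereocentre on a carbon that is CH2 in the target. A secondary alkyl C–B bond must therefore be replaced by C–H afterwards. A β-aryl-substituted alkenyl ate complex with a benzylic migrating group is at the edge of the known scope. Direct transfer of the benzyl group to palladium would give a simple cross-coupling product. The arm has to travel as a ketal beside an alkenyl lithium.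
- Comparison: the chosen plan is less convergent and needs a bromine placeholder and two redox adjustments. Against that, every C–C bond in it is formed by a long-established reaction type with a close precedent, and no carbon substituent has to be removed afterwards.

Key step: step 6

Remarks on the chemistry (assumptions):
- The ligand is written as (R)-BINAP. The sense of induction for a 1,1-diaryl alkene has to be confirmed on the first run. If it is the reverse, (S)-BINAP is used and nothing else changes.
- Compounds 1, 4, 12 and 16 are taken to be commercially available.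

## Route

Step 1
Reactants: 1 4-bromo-3-hydroxybenzaldehyde
Product: 2 4-bromo-5-hydroxy-2-iodobenzaldehyde
Conditions: NIS (1.05 equiv), TsOH·H2O (10 mol %), MeCN, 0 °C to rt
Reagents that add atoms: N-iodosuccinimide, O=C1CCC(=O)N1I
Why: Electrophilic aromatic iodination; the phenol directs to its free para position, and the only other activated site lies between OH and CHO and is hindered, so iodine should enter ortho to the formyl group where the vinyl unit is needed.

Step 2
Reactants: 2 4-bromo-5-hydroxy-2-iodobenzaldehyde
Product: 3 5-(benzyloxy)-4-bromo-2-iodobenzaldehyde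
Conditions: BnBr (1.1 equiv), K2CO3, DMF, rt
Reagents that add atoms: benzyl bromide, BrCc1ccccc1
Why: Williamson ether synthesis on the phenoxide; the benzyl ether is the phenol protecting group of the whole route and is inert until the final hydrogenolysis.

Step 3
Reactants: 4 1-[4-(benzyloxy)phenyl]ethan-1-one
Product: 5 1-[4-(benzyloxy)phenyl]ethenyl trifluoromethanesulfonate
Conditions: KN(SiMe3)2, THF, −78 °C; then PhNTf2, −78 to 0 °C
Reagents that add atoms: N-phenylbis(trifluoromethanesulfonimide), O=S(=O)(N(c1ccccc1)S(=O)(=O)C(F)(F)F)C(F)(F)F
Why: Enol triflate formation by O-sulfonylation of the potassium enolate; the methyl ketone has a single enolisable position, so only one alkenyl triflate can form.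

Step 4
Reactants: 5 1-[4-(benzyloxy)phenyl]ethenyl trifluoromethanesulfonate
Product: 6 2-{1-[4-(benzyloxy)phenyl]ethenyl}-4,4,5,5-tetramethyl-1,3,2-dioxaborolane
Conditions: B2pin2, PdCl2(PPh3)2 (3 mol %), PPh3 (6 mol %), KOPh, toluene, 50 °C
Reagents that add atoms: bis(pinacolato)diboron, CC1(C)OB(OC1(C)C)B1OC(C)(C)C(C)(C)O1
Why: Miyaura borylation of an alkenyl triflate; the weak base KOPh promotes boron transfer without coupling the product boronate to unreacted triflate.

Step 5
Reactants: 3 5-(benzyloxy)-4-bromo-2-iodobenzaldehyde; 6 2-{1-[4-(benzyloxy)phenyl]ethenyl}-4,4,5,5-tetramethyl-1,3,2-dioxaborolane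
Product: 7 5-(benzyloxy)-4-bromo-2-{1-[4-(benzyloxy)phenyl]ethenyl}benzaldehyde
Conditions: Pd(PPh3)4 (5 mol %), Na2CO3 (2 M aq), DME, 70 °C
Reagents that add atoms: none
Why: Suzuki–Miyaura coupling; zerovalent palladium inserts into the C–I bond ortho to the formyl group much faster than into the C–Br bond, so the bromine should remain as the handle for the arm.

Step 6
Reactants: 7 5-(benzyloxy)-4-bromo-2-{1-[4-(benzyloxy)phenyl]ethenyl}benzaldehyde
Product: 8 (3R)-6-(benzyloxy)-5-bromo-3-[4-(benzyloxy)phenyl]-2,3-dihydro-1H-inden-1-one
Conditions: [Rh(cod)2]BF4 (5 mol %), (R)-BINAP (5.5 mol %), catalyst activated under H2 then Ar, acetone, 25 °C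
Reagents that add atoms: none
Why: Intramolecular alkene hydroacylation, the closest known reaction type being the rhodium–bisphosphine cyclisation of 2-(α-substituted vinyl)benzaldehydes to 3-substituted indan-1-ones. Monovalent rhodium inserts into the aldehyde C–H bond to give a trivalent acyl rhodium hydride that is held by the ortho alkene, and this chelation keeps decarbonylation slow. The hydride migrates to the internal alkene carbon, which becomes C3, and rhodium takes the terminal CH2, giving a six-membered acyl–alkyl rhodacycle; reductive elimination then joins the acyl carbon to CH2. The five-membered ketone ring thus closes with both alkene carbons inside it, a formal 5-endo-trig closure that is possible because the bond forms by reductive elimination at the metal and not by direct attack on the alkene. The opposite regiochemistry would require a five-membered rhodacycle on the way to a strained benzocyclobutenone and is not expected. C3 is the only new stereocentre and is set under catalyst control: the chiral pocket of (R)-BINAP decides which face of the 1,1-diaryl alkene receives the hydride, and delivery to the Si face (ring B > ring A > CH2) gives the (3R) ketone. The step needs C–H activation to win over C–Br activation, which the mild temperature and the slow oxidative addition of aryl bromides to cationic monovalent rhodium should secure, and it needs the two aryl groups on the alkene to be told apart, which is helped by ring B being locked in the chelate while ring A is free.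

Step 7
Reactants: 8 (3R)-6-(benzyloxy)-5-bromo-3-[4-(benzyloxy)phenyl]-2,3-dihydro-1H-inden-1-one
Product: 9 (4R)-7-(benzyloxy)-6-bromo-4-[4-(benzyloxy)phenyl]-3,4-dihydro-2H-chromen-2-one
Conditions: mCPBA (2 equiv), TsOH·H2O (10 mol %), CH2Cl2, 4 °C
Reagents that add atoms: 3-chloroperoxybenzoic acid, OOC(=O)c1cccc(Cl)c1
Why: Baeyer–Villiger oxidation; in the Criegee adduct the aryl carbon migrates in preference to the primary CH2, as is usual for 3-arylindan-1-ones under acid-promoted peracid conditions, and the para bromine and meta benzyloxy group lower that aptitude only slightly. The stereocentre is not involved, and no acid-labile group or second ketone is present at this stage.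

Step 8
Reactants: 9 (4R)-7-(benzyloxy)-6-bromo-4-[4-(benzyloxy)phenyl]-3,4-dihydro-2H-chromen-2-one
Product: 10 5-(benzyloxy)-4-bromo-2-{(1R)-1-[4-(benzyloxy)phenyl]-3-hydroxypropyl}phenol
Conditions: LiBH4, THF, 0 °C to rt
Reagents that add atoms: none
Why: Hydride reduction of an aryl ester (lactone) to the phenol and the primary alcohol; LiBH4 leaves the aryl bromide and the benzyl ethers alone, and C* is β to the carbonyl and cannot epimerise.

Step 9
Reactants: 10 5-(benzyloxy)-4-bromo-2-{(1R)-1-[4-(benzyloxy)phenyl]-3-hydroxypropyl}phenol
Product: 11 (3R)-3-[2,4-bis(benzyloxy)-5-bromophenyl]-3-[4-(benzyloxy)phenyl]propan-1-ol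
Conditions: BnBr (1.05 equiv), K2CO3, acetone, 50 °C
Reagents that add atoms: benzyl bromide, BrCc1ccccc1
Why: Chemoselective Williamson etherification; carbonate deprotonates only the phenol, so the primary alcohol stays free, and capping the phenol prevents its later closure onto the activated chain end to a chroman.

Step 10
Reactants: 12 4-(benzyloxy)benzaldehyde
Product: 13 1-[4-(benzyloxy)phenyl]prop-2-en-1-ol (racemic)
Conditions: CH2=CHMgBr, THF, 0 °C
Reagents that add atoms: vinylmagnesium bromide, C=C[Mg]Br
Why: Grignard addition to an aldehyde; the racemic carbinol centre is of no consequence because it becomes the ketone carbon in the next step.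

Step 11
Reactants: 11 (3R)-3-[2,4-bis(benzyloxy)-5-bromophenyl]-3-[4-(benzyloxy)phenyl]propan-1-ol; 13 1-[4-(benzyloxy)phenyl]prop-2-en-1-ol
Product: 14 3-[2,4-bis(benzyloxy)-5-{(1R)-1-[4-(benzyloxy)phenyl]-3-hydroxypropyl}phenyl]-1-[4-(benzyloxy)phenyl]propan-1-one
Conditions: Pd(OAc)2 (5 mol %), P(o-tol)3 (10 mol %), NaHCO3, Bu4NCl, DMF, 100 °C
Reagents that add atoms: none
Why: Heck reaction of an aryl bromide with a secondary allylic alcohol: the arylpalladium adds to the terminal alkene carbon, β-hydride elimination runs towards the carbinol carbon and the enol tautomerises, so the β-aryl ketone forms directly. The primary alcohol, the benzyl ethers and C* are spectators under hydrogencarbonate.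

Step 12
Reactants: 14 3-[2,4-bis(benzyloxy)-5-{(1R)-1-[4-(benzyloxy)phenyl]-3-hydroxypropyl}phenyl]-1-[4-(benzyloxy)phenyl]propan-1-one
Product: 15 3-[2,4-bis(benzyloxy)-5-{(1R)-1-[4-(benzyloxy)phenyl]-3-iodopropyl}phenyl]-1-[4-(benzyloxy)phenyl]propan-1-one
Conditions: I2, PPh3, imidazole, CH2Cl2, 0 °C to rt
Reagents that add atoms: iodine, II
Why: Appel iodination of the primary alcohol; the conditions are neutral, the ketone is untouched, and the reacting carbon is not a stereocentre.

Step 13
Reactants: 16 4-bromo-3-methoxyphenol
Product: 17 4-(benzyloxy)-1-bromo-2-methoxybenzene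
Conditions: BnBr (1.1 equiv), K2CO3, DMF, rt
Reagents that add atoms: benzyl bromide, BrCc1ccccc1
Why: Williamson ether synthesis; it gives ring C with its methyl ether in place and its phenol masked like the others.

Step 14
Reactants: 15 3-[2,4-bis(benzyloxy)-5-{(1R)-1-[4-(benzyloxy)phenyl]-3-iodopropyl}phenyl]-1-[4-(benzyloxy)phenyl]propan-1-one; 17 4-(benzyloxy)-1-bromo-2-methoxybenzene
Product: 19 3-[2,4-bis(benzyloxy)-5-{(1R)-3-[4-(benzyloxy)-2-methoxyphenyl]-1-[4-(benzyloxy)phenyl]propyl}phenyl]-1-[4-(benzyloxy)phenyl]propan-1-one, via alkylzinc iodide 18 (not isolated)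
Conditions: Zn dust (Me3SiCl-activated), LiCl, THF, 40 °C; then 17, Pd(OAc)2 (2 mol %), SPhos (4 mol %), THF, 50 °C
Reagents that add atoms: zinc, [Zn] (held in 18, not in 19)
Why: Negishi coupling; zinc inserts into the primary C–I bond to an alkylzinc iodide that tolerates the aryl ketone, and the bulky biarylphosphine favours oxidative addition and reductive elimination with the electron-rich ortho-methoxy aryl bromide. No benzylic oxygen is created, so nothing has to be removed beside the arm ketone.

Step 15
Reactants: 19 3-[2,4-bis(benzyloxy)-5-{(1R)-3-[4-(benzyloxy)-2-methoxyphenyl]-1-[4-(benzyloxy)phenyl]propyl}phenyl]-1-[4-(benzyloxy)phenyl]propan-1-one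
Product: 20 3-[2,4-dihydroxy-5-{(1R)-3-(4-hydroxy-2-methoxyphenyl)-1-(4-hydroxyphenyl)propyl}phenyl]-1-(4-hydroxyphenyl)propan-1-one
Conditions: H2 (1 atm), palladium on carbon (10 wt % Pd), EtOAc–MeOH, rt
Reagents that add atoms: none
Why: Catalytic hydrogenolysis of the four benzyl aryl ethers under neutral conditions; the 4-hydroxyphenyl ketone is a deactivated carbonyl of the kind that survives in dihydrochalcone preparations, the methyl ether is inert and C* is untouched. The reaction should be stopped as soon as debenzylation is complete.

## Compound list

1 | 4-bromo-3-hydroxybenzaldehyde | O=Cc1ccc(Br)c(O)c1 | starting material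
2 | 4-bromo-5-hydroxy-2-iodobenzaldehyde | O=Cc1cc(O)c(Br)cc1I | intermediate
3 | 5-(benzyloxy)-4-bromo-2-iodobenzaldehyde | O=Cc1cc(OCc2ccccc2)c(Br)cc1I | intermediate
4 | 1-[4-(benzyloxy)phenyl]ethan-1-one | CC(=O)c1ccc(OCc2ccccc2)cc1 | starting material
5 | 1-[4-(benzyloxy)phenyl]ethenyl trifluoromethanesulfonate | C=C(OS(=O)(=O)C(F)(F)F)c1ccc(OCc2ccccc2)cc1 | intermediate
6 | 2-{1-[4-(benzyloxy)phenyl]ethenyl}-4,4,5,5-tetramethyl-1,3,2-dioxaborolane | C=C(B1OC(C)(C)C(C)(C)O1)c1ccc(OCc2ccccc2)cc1 | intermediate
7 | 5-(benzyloxy)-4-bromo-2-{1-[4-(benzyloxy)phenyl]ethenyl}benzaldehyde | O=Cc1cc(OCc2ccccc2)c(Br)cc1C(=C)c1ccc(OCc2ccccc2)cc1 | intermediate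
8 | (3R)-6-(benzyloxy)-5-bromo-3-[4-(benzyloxy)phenyl]-2,3-dihydro-1H-inden-1-one | O=C1C[C@H](c2ccc(OCc3ccccc3)cc2)c2cc(Br)c(OCc3ccccc3)cc21 | intermediate
9 | (4R)-7-(benzyloxy)-6-bromo-4-[4-(benzyloxy)phenyl]-3,4-dihydro-2H-chromen-2-one | O=C1C[C@H](c2ccc(OCc3ccccc3)cc2)c2cc(Br)c(OCc3ccccc3)cc2O1 | intermediate
10 | 5-(benzyloxy)-4-bromo-2-{(1R)-1-[4-(benzyloxy)phenyl]-3-hydroxypropyl}phenol | OCC[C@H](c1ccc(OCc2ccccc2)cc1)c1cc(Br)c(OCc2ccccc2)cc1O | intermediate
11 | (3R)-3-[2,4-bis(benzyloxy)-5-bromophenyl]-3-[4-(benzyloxy)phenyl]propan-1-ol | OCC[C@H](c1ccc(OCc2ccccc2)cc1)c1cc(Br)c(OCc2ccccc2)cc1OCc1ccccc1 | intermediate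
12 | 4-(benzyloxy)benzaldehyde | O=Cc1ccc(OCc2ccccc2)cc1 | starting material
13 | 1-[4-(benzyloxy)phenyl]prop-2-en-1-ol (racemic) | C=CC(O)c1ccc(OCc2ccccc2)cc1 | intermediate
14 | 3-[2,4-bis(benzyloxy)-5-{(1R)-1-[4-(benzyloxy)phenyl]-3-hydroxypropyl}phenyl]-1-[4-(benzyloxy)phenyl]propan-1-one | OCC[C@H](c1ccc(OCc2ccccc2)cc1)c1cc(CCC(=O)c2ccc(OCc3ccccc3)cc2)c(OCc2ccccc2)cc1OCc1ccccc1 | intermediate
15 | 3-[2,4-bis(benzyloxy)-5-{(1R)-1-[4-(benzyloxy)phenyl]-3-iodopropyl}phenyl]-1-[4-(benzyloxy)phenyl]propan-1-one | ICC[C@H](c1ccc(OCc2ccccc2)cc1)c1cc(CCC(=O)c2ccc(OCc3ccccc3)cc2)c(OCc2ccccc2)cc1OCc1ccccc1 | intermediate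
16 | 4-bromo-3-methoxyphenol | COc1cc(O)ccc1Br | starting material
17 | 4-(benzyloxy)-1-bromo-2-methoxybenzene | COc1cc(OCc2ccccc2)ccc1Br | intermediate
18 | {(3R)-3-[2,4-bis(benzyloxy)-5-{3-[4-(benzyloxy)phenyl]-3-oxopropyl}phenyl]-3-[4-(benzyloxy)phenyl]propyl}(iodo)zinc | I[Zn]CC[C@H](c1ccc(OCc2ccccc2)cc1)c1cc(CCC(=O)c2ccc(OCc3ccccc3)cc2)c(OCc2ccccc2)cc1OCc1ccccc1 | intermediate (not isolated)
19 | 3-[2,4-bis(benzyloxy)-5-{(1R)-3-[4-(benzyloxy)-2-methoxyphenyl]-1-[4-(benzyloxy)phenyl]propyl}phenyl]-1-[4-(benzyloxy)phenyl]propan-1-one | COc1cc(OCc2ccccc2)ccc1CC[C@H](c1ccc(OCc2ccccc2)cc1)c1cc(CCC(=O)c2ccc(OCc3ccccc3)cc2)c(OCc2ccccc2)cc1OCc1ccccc1 | intermediate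
20 | 3-[2,4-dihydroxy-5-{(1R)-3-(4-hydroxy-2-methoxyphenyl)-1-(4-hydroxyphenyl)propyl}phenyl]-1-(4-hydroxyphenyl)propan-1-one (CNP0253987.1) | COc1cc(O)ccc1CC[C@H](c1ccc(O)cc1)c1cc(CCC(=O)c2ccc(O)cc2)c(O)cc1O | target

## Step count and least certain steps

Total: 15 steps. Longest linear sequence: 11 steps (steps 1, 2, 5, 6, 7, 8, 9, 11, 12, 14 and 15).

**Step 6 (key step).** The most likely failure is poor facial discrimination, because both substituents on the alkene are flat aryl rings of similar size. A slow cyclisation could also lose catalyst through decarbonylation. The fallback sets out from 7 and comes back at 8.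
- The aldehyde 7 is cyclised without asking for enantiocontrol, using the achiral complex [Rh(nbd)(dppe)]BF4 after hydrogenation. This gives racemic 6-(benzyloxy)-5-bromo-3-[4-(benzyloxy)phenyl]-2,3-dihydro-1H-inden-1-one F1.
- Dehydrogenation with IBX in DMSO at 65 °C gives 6-(benzyloxy)-5-bromo-3-[4-(benzyloxy)phenyl]-1H-inden-1-one F2, in which the stereocentre is erased.
- Corey–Bakshi–Shibata reduction (BH3·SMe2, with the oxazaborolidine enantiomer chosen to give the 1R carbinol) gives (1R)-6-(benzyloxy)-5-bromo-3-[4-(benzyloxy)phenyl]-1H-inden-1-ol F3.
- Warming F3 with DABCO in THF at 60 °C moves the carbinol hydrogen suprafacially from C1 to C3. This should give the (3R) ketone 8.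

In this fallback the stereocentre is set at a carbonyl carbon by a reagent and then transferred. It no longer depends on distinguishing two aryl rings.

**Step 11.** The likely problems are slow oxidative addition of the electron-rich, ortho-alkoxy aryl bromide, reduction of the C–Br bond, and isomerisation of the allylic alcohol to the propiophenone before it couples. The fallback sets out from 11 and comes back at 14. The arm is delivered as a palladium homoenolate instead of through an alkene insertion.
- 1-[4-(benzyloxy)phenyl]cyclopropan-1-ol F4 is made by Kulinkovich cyclopropanation of the commercial methyl ester of 4-(benzyloxy)benzoic acid (EtMgBr, Ti(OiPr)4).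
- F4 is coupled with 11 using Pd(OAc)2, XPhos and Cs2CO3 in toluene at 80 °C. The palladium alkoxide opens by β-carbon elimination, and reductive elimination gives the β-aryl ketone 14 directly.

**Step 14.** Zinc insertion may be incomplete, or the alkylzinc may be protonated, which leaves a reduced chain. The coupling with the hindered, electron-rich bromide may also be slow. The fallback sets out from 15 and 17 and comes back at 19. Both partners are used as electrophiles in a nickel-catalysed reductive cross-coupling (NiI2, 4,4'-di-tert-butyl-2,2'-bipyridine, Zn powder, NaI, DMA, 60 °C). The chain enters as an alkyl radical, so no organometallic reagent has to be made beforehand, and the ketone is tolerated. No new compound is made.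

**Step 1.** Iodination may occur in part at the position between the hydroxyl and formyl groups, or twice. The fallback sets out from 1 and comes back at 3. The order is reversed and the directing group changed.
- Benzylation first (BnBr, K2CO3, DMF) gives 3-(benzyloxy)-4-bromobenzaldehyde F5.
- F5 is iodinated with I2 and AgOSO2CF3 in CH2Cl2. Iodination is then directed by the ether to its para position, and the site between the ether and the formyl group is more hindered than in the phenol, so 3 should form directly.

## Further compounds

F1 | step 6 | racemic 6-(benzyloxy)-5-bromo-3-[4-(benzyloxy)phenyl]-2,3-dihydro-1H-inden-1-one | O=C1CC(c2ccc(OCc3ccccc3)cc2)c2cc(Br)c(OCc3ccccc3)cc21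
F2 | step 6 | 6-(benzyloxy)-5-bromo-3-[4-(benzyloxy)phenyl]-1H-inden-1-one | O=C1C=C(c2ccc(OCc3ccccc3)cc2)c2cc(Br)c(OCc3ccccc3)cc21
F3 | step 6 | (1R)-6-(benzyloxy)-5-bromo-3-[4-(benzyloxy)phenyl]-1H-inden-1-ol | O[C@@H]1C=C(c2ccc(OCc3ccccc3)cc2)c2cc(Br)c(OCc3ccccc3)cc21
F4 | step 11 | 1-[4-(benzyloxy)phenyl]cyclopropan-1-ol | OC1(CC1)c1ccc(OCc2ccccc2)cc1
F0 | step 14 | none | none
F5 | step 1 | 3-(benzyloxy)-4-bromobenzaldehyde | O=Cc1ccc(Br)c(OCc2ccccc2)c1
A1 | alternative 1 | 3,3-bis[4-(benzyloxy)phenyl]propanoic acid | OC(=O)CC(c1ccc(OCc2ccccc2)cc1)c1ccc(OCc2ccccc2)cc1
A2 | alternative 1 | (4R)-7-(benzyloxy)-4-[4-(benzyloxy)phenyl]-3,4-dihydro-2H-chromen-2-one | O=C1C[C@H](c2ccc(OCc3ccccc3)cc2)c2ccc(OCc3ccccc3)cc2O1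
A3 | alternative 2 | 2-[4-(benzyloxy)phenyl]-2-(2-{2,4-bis(benzyloxy)-5-[(3R)-5-[4-(benzyloxy)-2-methoxyphenyl]pent-1-yn-3-yl]phenyl}ethyl)-1,3-dioxolane | COc1cc(OCc2ccccc2)ccc1CC[C@H](C#C)c1cc(CCC2(c3ccc(OCc4ccccc4)cc3)OCCO2)c(OCc2ccccc2)cc1OCc1ccccc1
A4 | alternative 2 | 2-[4-(benzyloxy)phenyl]-2-(2-{2,4-bis(benzyloxy)-5-[(1R)-3-[4-(benzyloxy)-2-methoxyphenyl]-1-{4-[(trimethylsilyl)oxy]cyclohexa-1,4-dien-1-yl}propyl]phenyl}ethyl)-1,3-dioxolane | COc1cc(OCc2ccccc2)ccc1CC[C@H](C1=CCC(O[Si](C)(C)C)=CC1)c1cc(CCC2(c3ccc(OCc4ccccc4)cc3)OCCO2)c(OCc2ccccc2)cc1OCc1ccccc1
A5 | alternative 3 | 2-[(1R,2R)-1-{2,4-bis(benzyloxy)-5-[2-(2-[4-(benzyloxy)phenyl]-1,3-dioxolan-2-yl)ethyl]phenyl}-3-[4-(benzyloxy)-2-methoxyphenyl]-1-[4-(benzyloxy)phenyl]propan-2-yl]-4,4,5,5-tetramethyl-1,3,2-dioxaborolane | COc1cc(OCc2ccccc2)ccc1C[C@@H](B1OC(C)(C)C(C)(C)O1)[C@H](c1ccc(OCc2ccccc2)cc1)c1cc(CCC2(c3ccc(OCc4ccccc4)cc3)OCCO2)c(OCc2ccccc2)cc1OCc1ccccc1
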